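**Plan**

Retrosynthesis: with the two phenols masked as MOM ethers and a C3=C4 double bond put back, ring C is cut at C4–C4a to give an aryl 1-arylpropargyl ether. That ether is cut at O1–C2 into a ring A phenol and a propargylic alcohol; the phenol is cut at the C6–CH2 bond of the prenyl group, the alcohol at C2–C3 (aldehyde plus acetylide).
Forward: phloroglucinol gives the mirror-symmetric 3,5-bis(MOM)-4-prenylphenol and 3,5-dimethoxybenzaldehyde gives the (S)-propargylic alcohol. The two are joined through O1–C2, ring C is then closed through C4–C4a, the C3=C4 bond is saturated and the MOM groups are removed.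
Enabling feature: C4a is ortho to O1 and to the C5 oxygen and para to the C7 oxygen, so it is the most nucleophilic carbon of ring A. With the prenyl group para to the ether oxygen, the two ortho carbons are equivalent, so 6-endo attack on a gold-bound terminal alkyne can only give the 5,7-dioxygenated 6-prenyl chromene.
Stereochemistry: C2 is the only stereocentre and is (R) in the target (O1 > aryl > C3 > H). It comes from a lipase resolution that leaves the (S)-alcohol, is inverted to (R) in the Mitsunobu etherification, and is a spectator afterwards.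

Key step: step 8

Remark: the lipase is assumed to follow its usual size preference (aryl as the large group), so the unreacted alcohol is (S); if the preference were reversed, the acetate would be saponified and used instead.

**Route**

Step 1
Reactants: 1 phloroglucinol
Product: 2 3,5-bis(methoxymethoxy)phenol
Conditions: MOMCl (2.0 equiv), i-Pr2NEt, DMF, 0 °C → rt; chromatography
Reagents that add atoms: chloromethyl methyl ether (MOMCl), COCCl
Why: Base-mediated O-alkylation (Williamson-type) of the triphenol with two equivalents of MOMCl should give the bis-ether as the main component of a statistical mixture, separable from the mono- and tris-ethers.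

Step 2
Reactants: 2 3,5-bis(methoxymethoxy)phenol
Product: 3 [3,5-bis(methoxymethoxy)phenoxy]tri(propan-2-yl)silane
Conditions: TIPSCl, imidazole, DMF, rt
Reagents that add atoms: chlorotri(propan-2-yl)silane (TIPSCl), CC(C)[Si](Cl)(C(C)C)C(C)C
Why: Imidazole-promoted silylation caps the remaining phenol as a bulky TIPS ether that resists n-BuLi and shields its two neighbouring ring positions in the next step.

Step 3
Reactants: 3 [3,5-bis(methoxymethoxy)phenoxy]tri(propan-2-yl)silane; 4 prenyl bromide (1-bromo-3-methylbut-2-ene)
Product: 6 [3,5-bis(methoxymethoxy)-4-(3-methylbut-2-enyl)phenoxy]tri(propan-2-yl)silane, via C4-aryllithium 5 (not isolated)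
Conditions: n-BuLi, THF, 0 °C; then CuI (10 mol %), 4, −78 °C → rt
Reagents that add atoms: none
Why: Directed ortho-metalation removes the proton flanked by the two chelating MOM ethers (the TIPS ether neither directs nor admits the base), and copper-catalysed allylic substitution of the aryllithium at the primary carbon of prenyl bromide (SN2, the tertiary terminus being too hindered for SN2′) installs the prenyl group.

Step 4
Reactants: 6 [3,5-bis(methoxymethoxy)-4-(3-methylbut-2-enyl)phenoxy]tri(propan-2-yl)silane
Product: 7 3,5-bis(methoxymethoxy)-4-(3-methylbut-2-enyl)phenol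
Conditions: TBAF, AcOH, THF, 0 °C → rt
Reagents that add atoms: none
Why: Fluoride-induced Si–O cleavage (desilylation) frees the phenol, while the MOM acetals and the alkene are inert to buffered fluoride.

Step 5
Reactants: 8 3,5-dimethoxybenzaldehyde; 9 ethynylmagnesium bromide
Product: 10 rac-1-(3,5-dimethoxyphenyl)prop-2-yn-1-ol
Conditions: THF, 0 °C; aqueous quench
Reagents that add atoms: none
Why: Grignard 1,2-addition of the acetylide to the aldehyde should give the racemic propargylic alcohol.

Step 6
Reactants: 10 rac-1-(3,5-dimethoxyphenyl)prop-2-yn-1-ol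
Product: 11 (1S)-1-(3,5-dimethoxyphenyl)prop-2-yn-1-ol
Conditions: immobilised Candida antarctica lipase B (Novozym 435), vinyl acetate, toluene, 30 °C, stopped just past half conversion; chromatography
Reagents that add atoms: none
Why: Lipase-catalysed kinetic resolution by irreversible transesterification should acetylate the (R)-alcohol (aryl large, ethynyl medium), leaving the (S)-alcohol in high enantiomeric purity as the source of the C2 configuration.

Step 7
Reactants: 7 3,5-bis(methoxymethoxy)-4-(3-methylbut-2-enyl)phenol; 11 (1S)-1-(3,5-dimethoxyphenyl)prop-2-yn-1-ol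
Product: 12 5-{[(1R)-1-(3,5-dimethoxyphenyl)prop-2-ynyl]oxy}-1,3-bis(methoxymethoxy)-2-(3-methylbut-2-enyl)benzene
Conditions: PPh3, DIAD, toluene, 0 °C → rt
Reagents that add atoms: none
Why: In this Mitsunobu etherification the phenol (pKa about 10) displaces the oxyphosphonium group by SN2 with inversion, turning the (S)-carbinol into the (R)-aryl ether, and the inductively withdrawing meta-methoxy groups disfavour an ionisation that would erode the configuration.

Step 8
Reactants: 12 5-{[(1R)-1-(3,5-dimethoxyphenyl)prop-2-ynyl]oxy}-1,3-bis(methoxymethoxy)-2-(3-methylbut-2-enyl)benzene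
Product: 13 (2R)-2-(3,5-dimethoxyphenyl)-5,7-bis(methoxymethoxy)-6-(3-methylbut-2-enyl)-2H-chromene
Conditions: [(t-Bu)2(2-biphenylyl)PAu(NCMe)]SbF6 (2 mol %), CH2Cl2, rt, dark; filtration through basic alumina
Reagents that add atoms: none
Why: The cationic monovalent gold centre binds the terminal alkyne as a π-acid, the ring A carbon ortho to the ether oxygen (the future C4a, also ortho to the C5 and para to the C7 acetal oxygen) attacks the terminal alkyne carbon anti to gold, and rearomatisation followed by protodeauration releases the 2H-chromene and the catalyst. The closest known reaction type is the gold- or platinum-catalysed intramolecular hydroarylation of aryl propargyl ethers to 2H-chromenes, a Friedel–Crafts-type alkenylation. Ring C closes in the 6-endo-dig mode through the new C4–C4a bond. No stereocentre is created; C2, set in step 7, lies outside the reacting π-system and should be carried through unchanged. The step needs 6-endo rather than 5-exo closure, which the terminal alkyne and the strongly nucleophilic arene favour; it needs no choice between ortho carbons, which the mirror symmetry of ring A removes; and it needs no C–O ionisation or sigmatropic shift, which the poorly cation-stabilising meta-dimethoxy ring B and the aprotic room-temperature conditions suppress.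

Step 9
Reactants: 13 (2R)-2-(3,5-dimethoxyphenyl)-5,7-bis(methoxymethoxy)-6-(3-methylbut-2-enyl)-2H-chromene
Product: 14 (2R)-2-(3,5-dimethoxyphenyl)-5,7-bis(methoxymethoxy)-6-(3-methylbut-2-enyl)chromane
Conditions: 2-O2NC6H4SO2NHNH2 (excess), Et3N, CH2Cl2, rt, dark
Reagents that add atoms: none
Why: Diimide reduction transfers H2 in a concerted syn fashion much faster to the cis-disubstituted C3=C4 bond than to the trisubstituted prenyl alkene, and the neutral metal-free medium leaves the benzylic C2–O bond, the MOM acetals and C2 untouched.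

Step 10
Reactants: 14 (2R)-2-(3,5-dimethoxyphenyl)-5,7-bis(methoxymethoxy)-6-(3-methylbut-2-enyl)chromane
Product: 15 (2R)-2-(3,5-dimethoxyphenyl)-6-(3-methylbut-2-enyl)chromane-5,7-diol
Conditions: HCl (3 M aq.), MeOH, rt → 40 °C
Reagents that add atoms: none
Why: Acid-catalysed acetal exchange with methanol (MOM solvolysis) releases both phenols; dilute acid near room temperature should neither add the freed phenols to the prenyl alkene nor ionise the C2–O bond, which ring B stabilises poorly.

**Compound list**

1 | phloroglucinol | Oc1cc(O)cc(O)c1 | starting material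
2 | 3,5-bis(methoxymethoxy)phenol | COCOc1cc(O)cc(OCOC)c1 | intermediate
3 | [3,5-bis(methoxymethoxy)phenoxy]tri(propan-2-yl)silane | COCOc1cc(OCOC)cc(O[Si](C(C)C)(C(C)C)C(C)C)c1 | intermediate
4 | prenyl bromide (1-bromo-3-methylbut-2-ene) | CC(C)=CCBr | starting material
5 | [2,6-bis(methoxymethoxy)-4-(triisopropylsilyloxy)phenyl]lithium | [Li]c1c(OCOC)cc(O[Si](C(C)C)(C(C)C)C(C)C)cc1OCOC | intermediate (not isolated)
6 | [3,5-bis(methoxymethoxy)-4-(3-methylbut-2-enyl)phenoxy]tri(propan-2-yl)silane | COCOc1cc(O[Si](C(C)C)(C(C)C)C(C)C)cc(OCOC)c1CC=C(C)C | intermediate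
7 | 3,5-bis(methoxymethoxy)-4-(3-methylbut-2-enyl)phenol | COCOc1cc(O)cc(OCOC)c1CC=C(C)C | intermediate
8 | 3,5-dimethoxybenzaldehyde | COc1cc(OC)cc(C=O)c1 | starting material
9 | ethynylmagnesium bromide | C#C[Mg]Br | starting material
10 | rac-1-(3,5-dimethoxyphenyl)prop-2-yn-1-ol | COc1cc(OC)cc(C(O)C#C)c1 | intermediate
11 | (1S)-1-(3,5-dimethoxyphenyl)prop-2-yn-1-ol | COc1cc(OC)cc([C@@H](O)C#C)c1 | intermediate
12 | 5-{[(1R)-1-(3,5-dimethoxyphenyl)prop-2-ynyl]oxy}-1,3-bis(methoxymethoxy)-2-(3-methylbut-2-enyl)benzene | COc1cc(OC)cc([C@H](Oc2cc(OCOC)c(CC=C(C)C)c(OCOC)c2)C#C)c1 | intermediate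
13 | (2R)-2-(3,5-dimethoxyphenyl)-5,7-bis(methoxymethoxy)-6-(3-methylbut-2-enyl)-2H-chromene | COc1cc(OC)cc([C@H]2C=Cc3c(cc(OCOC)c(CC=C(C)C)c3OCOC)O2)c1 | intermediate
14 | (2R)-2-(3,5-dimethoxyphenyl)-5,7-bis(methoxymethoxy)-6-(3-methylbut-2-enyl)chromane | COc1cc(OC)cc([C@H]2CCc3c(cc(OCOC)c(CC=C(C)C)c3OCOC)O2)c1 | intermediate
15 | (2R)-2-(3,5-dimethoxyphenyl)-6-(3-methylbut-2-enyl)chromane-5,7-diol | COc1cc(OC)cc([C@H]2CCc3c(cc(O)c(CC=C(C)C)c3O)O2)c1 | target

**Count and risks**

Total steps: 10. Longest linear sequence: 8 steps (steps 1–4 and 7–10 from phloroglucinol); steps 5–6 form the second branch.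

Steps most likely to fail:

1. Step 8. The risks are loss of configurational purity at C2 (gold- or trace-acid-induced C–O ionisation, or a competing sigmatropic shift) and acid-promoted oligomerisation of the electron-rich chromene as it forms. The fallback closes ring C through O1–C2 instead; it sets out from phenol 7 and rejoins the route at 14, bypassing 12 and 13. Magnesium-mediated ortho-formylation of 7 (MgCl2, Et3N, paraformaldehyde, MeCN, reflux) should give 6-hydroxy-2,4-bis(methoxymethoxy)-3-(3-methylbut-2-enyl)benzaldehyde F1. Claisen–Schmidt condensation with commercial 3,5-dimethoxyacetophenone (KOH, EtOH) should give (E)-1-(3,5-dimethoxyphenyl)-3-[6-hydroxy-2,4-bis(methoxymethoxy)-3-(3-methylbut-2-enyl)phenyl]prop-2-en-1-one F2. Conjugate reduction with [(Ph3P)CuH]6 and PhSiH3 should give 1-(3,5-dimethoxyphenyl)-3-[6-hydroxy-2,4-bis(methoxymethoxy)-3-(3-methylbut-2-enyl)phenyl]propan-1-one F3, leaving the prenyl alkene alone. Asymmetric transfer hydrogenation with RuCl(p-cymene)[(S,S)-TsDPEN] in HCO2H/Et3N should give 2-[(3S)-3-(3,5-dimethoxyphenyl)-3-hydroxypropyl]-3,5-bis(methoxymethoxy)-4-(3-methylbut-2-enyl)phenol F4. Intramolecular Mitsunobu etherification (PPh3, DIAD, THF) then closes the pyran ring with inversion to give 14.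

2. Step 9. The risks are over-reduction reaching the prenyl alkene, or stalling short of full conversion while the sensitive chromene degrades. The fallback saturates C3=C4 before any prenyl group is present; it sets out from aryllithium 5 and rejoins the route at 14. Quenching 5 with BrCF2CF2Br should give [4-bromo-3,5-bis(methoxymethoxy)phenoxy]tri(propan-2-yl)silane F5, and TBAF/AcOH then 4-bromo-3,5-bis(methoxymethoxy)phenol F6. Mitsunobu etherification with 11 should give 2-bromo-5-{[(1R)-1-(3,5-dimethoxyphenyl)prop-2-ynyl]oxy}-1,3-bis(methoxymethoxy)benzene F7. The gold-catalysed hydroarylation of step 8 should give (2R)-6-bromo-2-(3,5-dimethoxyphenyl)-5,7-bis(methoxymethoxy)-2H-chromene F8. With no other alkene present, the C3=C4 bond is reduced by excess diimide or by H2 over RhCl(PPh3)3, both of which spare the aryl bromide, to give (2R)-6-bromo-2-(3,5-dimethoxyphenyl)-5,7-bis(methoxymethoxy)chromane F9. Bromine–lithium exchange (n-BuLi, THF, −78 °C) should give [(2R)-2-(3,5-dimethoxyphenyl)-5,7-bis(methoxymethoxy)chroman-6-yl]lithium F10, and copper-catalysed allylation with prenyl bromide 4 (CuI) then gives 14.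

3. Step 7. The risks are partial ionisation at the benzylic, propargylic carbon eroding enantiomeric purity, or SN2′ attack leading to an allenyl ether. The fallback replaces the stereospecific displacement by an enantioconvergent one; it sets out from racemic alcohol 10 and rejoins the route at 12, making step 6 unnecessary. Methyl chloroformate and pyridine should convert 10 into rac-1-(3,5-dimethoxyphenyl)prop-2-ynyl methyl carbonate F11. Copper-catalysed enantioselective propargylic etherification with phenol 7 (CuOTf·0.5C6H6, chiral 2,6-bis(oxazolinyl)pyridine ligand, i-Pr2NEt, MeOH, −20 °C) then proceeds through a copper allenylidene that no longer carries the original stereocentre. The ligand antipode is chosen to deliver the (R)-ether 12; C-alkylation of the electron-rich phenol is the side reaction to watch.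

**Further compounds**

F1 | step 8 | 6-hydroxy-2,4-bis(methoxymethoxy)-3-(3-methylbut-2-enyl)benzaldehyde | O=Cc1c(O)cc(OCOC)c(CC=C(C)C)c1OCOC
F2 | step 8 | (E)-1-(3,5-dimethoxyphenyl)-3-[6-hydroxy-2,4-bis(methoxymethoxy)-3-(3-methylbut-2-enyl)phenyl]prop-2-en-1-one | COc1cc(OC)cc(C(=O)/C=C/c2c(O)cc(OCOC)c(CC=C(C)C)c2OCOC)c1
F3 | step 8 | 1-(3,5-dimethoxyphenyl)-3-[6-hydroxy-2,4-bis(methoxymethoxy)-3-(3-methylbut-2-enyl)phenyl]propan-1-one | COc1cc(OC)cc(C(=O)CCc2c(O)cc(OCOC)c(CC=C(C)C)c2OCOC)c1
F4 | step 8 | 2-[(3S)-3-(3,5-dimethoxyphenyl)-3-hydroxypropyl]-3,5-bis(methoxymethoxy)-4-(3-methylbut-2-enyl)phenol | COc1cc(OC)cc([C@@H](O)CCc2c(O)cc(OCOC)c(CC=C(C)C)c2OCOC)c1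
F5 | step 9 | [4-bromo-3,5-bis(methoxymethoxy)phenoxy]tri(propan-2-yl)silane | COCOc1cc(O[Si](C(C)C)(C(C)C)C(C)C)cc(OCOC)c1Br
F6 | step 9 | 4-bromo-3,5-bis(methoxymethoxy)phenol | COCOc1cc(O)cc(OCOC)c1Br
F7 | step 9 | 2-bromo-5-{[(1R)-1-(3,5-dimethoxyphenyl)prop-2-ynyl]oxy}-1,3-bis(methoxymethoxy)benzene | COc1cc(OC)cc([C@H](Oc2cc(OCOC)c(Br)c(OCOC)c2)C#C)c1
F8 | step 9 | (2R)-6-bromo-2-(3,5-dimethoxyphenyl)-5,7-bis(methoxymethoxy)-2H-chromene | COc1cc(OC)cc([C@H]2C=Cc3c(cc(OCOC)c(Br)c3OCOC)O2)c1
F9 | step 9 | (2R)-6-bromo-2-(3,5-dimethoxyphenyl)-5,7-bis(methoxymethoxy)chromane | COc1cc(OC)cc([C@H]2CCc3c(cc(OCOC)c(Br)c3OCOC)O2)c1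
F10 | step 9 | [(2R)-2-(3,5-dimethoxyphenyl)-5,7-bis(methoxymethoxy)chroman-6-yl]lithium | COc1cc(OC)cc([C@H]2CCc3c(cc(OCOC)c([Li])c3OCOC)O2)c1
F11 | step 7 | rac-1-(3,5-dimethoxyphenyl)prop-2-ynyl methyl carbonate | COC(=O)OC(C#C)c1cc(OC)cc(OC)c1
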